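**Strategy.** Ring C is disconnected at C2–C3. C2 carries O1 and the 3,4,5-trimethoxyphenyl ring B, so it can be unmasked as an aryloxy-stabilised benzylic cation; C3 lies α to the C4 ketone on ring A, so it can be carried as an enol silane. One catalytic operation under a chiral counter-anion joins the two, closing ring C and setting C2 as (S). The precursor is an acetophenone enol silane in which the ring oxygen para to prenyl bears a CH(OPiv)Ar hemiacetal ester, chosen because pivalate ionises far more readily than the aryloxide, and the oxygen next to prenyl bears TBS. A para-Claisen–Cope relay fixes the prenyl position beforehand.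

Key step: step 6

Remark on the design: an alkoxy group is avoided as the expendable substituent at C2, because aryl alkyl acetals ionise mainly by loss of the phenol, which would cut O1–C2; an acyloxy group directs ionisation the required way.
Remark on the chemistry: the sense of induction of a new ion-pair reaction cannot be predicted with certainty; the catalyst enantiomer is chosen to give the (2S)-product.

Step 1
Reactants: 1 1-(2,6-dihydroxy-4-methoxyphenyl)ethanone; 2 prenyl bromide
Product: 3 1-[2-hydroxy-4-methoxy-6-(3-methylbut-2-enyloxy)phenyl]ethanone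
Conditions: K2CO3 (1.2 equiv), acetone, reflux
Reagents that add atoms: none
Why: Williamson etherification of the symmetrical diol, in which the second hydroxyl becomes chelated to the ketone and much less acidic once the first is alkylated, so the mono-ether should dominate and no regiochemical question arises.

Step 2
Reactants: 3 1-[2-hydroxy-4-methoxy-6-(3-methylbut-2-enyloxy)phenyl]ethanone
Product: 4 1-[2-(tert-butyldimethylsilyloxy)-4-methoxy-6-(3-methylbut-2-enyloxy)phenyl]ethanone
Conditions: TBSCl, imidazole, DMF, 40 °C
Reagents that add atoms: tert-butyldimethylsilyl chloride CC(C)(C)[Si](C)(C)Cl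
Why: Imidazole-promoted silyl ether formation blocks the remaining phenol, so that step 3 frees only the other oxygen, and an aryl TBS ether should survive the heat and the bases that follow.

Step 3
Reactants: 4 1-[2-(tert-butyldimethylsilyloxy)-4-methoxy-6-(3-methylbut-2-enyloxy)phenyl]ethanone
Product: 7 1-[2-(tert-butyldimethylsilyloxy)-6-hydroxy-4-methoxy-3-(3-methylbut-2-enyl)phenyl]ethanone, via ortho-dienone 5 (not isolated), via para-dienone 6 (not isolated)
Conditions: PhNEt2, 195 °C, argon
Reagents that add atoms: none
Why: Aromatic para-Claisen–Cope rearrangement, in which a [3,3] shift to the ortho-dienone, a second [3,3] (Cope) shift to the carbon para to the ether oxygen and tautomerisation put prenyl between OTBS and OMe and free the hydroxyl remote from it, as with related prenyl ethers of protected phloroacetophenones.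

Step 4
Reactants: 7 1-[2-(tert-butyldimethylsilyloxy)-6-hydroxy-4-methoxy-3-(3-methylbut-2-enyl)phenyl]ethanone; 8 3,4,5-trimethoxybenzaldehyde
Product: 10 [2-acetyl-3-(tert-butyldimethylsilyloxy)-5-methoxy-4-(3-methylbut-2-enyl)phenoxy](3,4,5-trimethoxyphenyl)methyl pivalate (racemic), via α-chloro ester 9 (not isolated)
Conditions: 8, t-BuCOCl (slightly less than 1 equiv per 8), ZnCl2 (cat.), CH2Cl2, 0 °C to rt; then sodium salt of 7 (NaH, THF), 0 °C; NaHCO3 work-up, Et3N-deactivated silica
Reagents that add atoms: pivaloyl chloride CC(C)(C)C(=O)Cl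
Why: ZnCl2-catalysed addition of the acyl chloride across the aldehyde gives the α-chloroalkyl ester, and the sodium phenoxide of 7 displaces its chloride (Williamson-type O-alkylation with an α-halo ester, as in acyloxyalkyl ether formation), the bulky pivaloyl group discouraging attack at the ester carbonyl; the new centre is racemic, which is of no consequence.

Step 5
Reactants: 10 [2-acetyl-3-(tert-butyldimethylsilyloxy)-5-methoxy-4-(3-methylbut-2-enyl)phenoxy](3,4,5-trimethoxyphenyl)methyl pivalate
Product: 11 [3-(tert-butyldimethylsilyloxy)-5-methoxy-4-(3-methylbut-2-enyl)-2-[1-(triethylsilyloxy)ethenyl]phenoxy](3,4,5-trimethoxyphenyl)methyl pivalate (racemic)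
Conditions: Et3SiCl (1.5 equiv), then KN(SiMe3)2 (1.2 equiv) added last, THF, −78 °C; pentane, filtration through basic alumina, used directly
Reagents that add atoms: chlorotriethylsilane CC[Si](Cl)(CC)CC
Why: Kinetic deprotonation of the methyl ketone with in situ O-silylation (internal-quench enol silane formation) keeps the enolate short-lived so that it should not attack the hindered pivalate, and a basic method is chosen because silyl triflate and amine would ionise the hemiacetal ester.

Step 6
Reactants: 11 [3-(tert-butyldimethylsilyloxy)-5-methoxy-4-(3-methylbut-2-enyl)-2-[1-(triethylsilyloxy)ethenyl]phenoxy](3,4,5-trimethoxyphenyl)methyl pivalate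
Product: 12 (2S)-5-(tert-butyldimethylsilyloxy)-7-methoxy-6-(3-methylbut-2-enyl)-2-(3,4,5-trimethoxyphenyl)chroman-4-one
Conditions: 3,3'-bis(2,4,6-triisopropylphenyl)-1,1'-binaphthyl-2,2'-diyl N-(trifluoromethylsulfonyl)phosphoramide (5 mol%, antipode chosen for the 2S flavanone), toluene, 0.02 M, −60 to −20 °C; cold NaHCO3 quench
Reagents that add atoms: none
Why: Proposed new method: the acid (after the first turnover, its triethylsilyl derivative) activates the pivalate carbonyl of 11, Et3SiOPiv departs and leaves an aryloxycarbenium ion O1=C2, stabilised by O1 and ring B and paired with the chiral phosphoramide anion; C3 of the tethered enol silane attacks it, and the silyloxocarbenium ion formed at C4 returns its silyl group to the anion, so no stoichiometric promoter is needed. The closest known reaction type is the addition of enol silanes to oxocarbenium ions released from acetals or lactol acetates under chiral Brønsted acid or silylium ion-pair catalysis, made intramolecular here in the manner of a Petasis–Ferrier closure. Ring C closes in a 6-(enolendo)-endo-trig mode, with both the enol C3=C4 bond and the O1=C2 bond inside the forming ring. The C2 stereocentre is set by the chiral counter-anion, which should shield one face of the planar cation; the racemic centre of 11 is erased on ionisation, so both enantiomers of 11 converge on one product. The step needs loss of the acyloxy and not the aryloxy group, which the more Lewis-basic and better-leaving pivalate secures, and it needs the 6-prenyl pattern, which is fixed because step 3 left only the oxygen remote from prenyl free to carry C2. No free hydroxyl or base is present, so the catalyst should not be quenched and the flavanone cannot open to a chalcone.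

Step 7
Reactants: 12 (2S)-5-(tert-butyldimethylsilyloxy)-7-methoxy-6-(3-methylbut-2-enyl)-2-(3,4,5-trimethoxyphenyl)chroman-4-one
Product: 13 artoflavanone
Conditions: HF·pyridine, pyridine, THF, 0 °C to rt (plastic vessel)
Reagents that add atoms: none
Why: Fluoride-driven cleavage of the aryl silyl ether (Si–F bond formation) under mildly acidic conditions should free the chelated 5-hydroxyl without enolising C3 or opening ring C, so the C2 configuration is kept.

**Compound list**

1 | 1-(2,6-dihydroxy-4-methoxyphenyl)ethanone | CC(=O)c1c(O)cc(OC)cc1O | starting material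
2 | prenyl bromide (1-bromo-3-methylbut-2-ene) | CC(C)=CCBr | starting material
3 | 1-[2-hydroxy-4-methoxy-6-(3-methylbut-2-enyloxy)phenyl]ethanone | CC(=O)c1c(O)cc(OC)cc1OCC=C(C)C | intermediate
4 | 1-[2-(tert-butyldimethylsilyloxy)-4-methoxy-6-(3-methylbut-2-enyloxy)phenyl]ethanone | CC(=O)c1c(O[Si](C)(C)C(C)(C)C)cc(OC)cc1OCC=C(C)C | intermediate
5 | ortho-dienone, 2-acetyl-3-(tert-butyldimethylsilyloxy)-5-methoxy-6-(2-methylbut-3-en-2-yl)cyclohexa-2,4-dien-1-one (racemic) | CC(=O)C1=C(O[Si](C)(C)C(C)(C)C)C=C(OC)C(C(C)(C)C=C)C1=O | intermediate (not isolated)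
6 | para-dienone, 2-acetyl-3-(tert-butyldimethylsilyloxy)-5-methoxy-4-(3-methylbut-2-enyl)cyclohexa-2,5-dien-1-one (racemic) | CC(=O)C1=C(O[Si](C)(C)C(C)(C)C)C(CC=C(C)C)C(OC)=CC1=O | intermediate (not isolated)
7 | 1-[2-(tert-butyldimethylsilyloxy)-6-hydroxy-4-methoxy-3-(3-methylbut-2-enyl)phenyl]ethanone | CC(=O)c1c(O)cc(OC)c(CC=C(C)C)c1O[Si](C)(C)C(C)(C)C | intermediate
8 | 3,4,5-trimethoxybenzaldehyde | COc1cc(C=O)cc(OC)c1OC | starting material
9 | chloro(3,4,5-trimethoxyphenyl)methyl pivalate (racemic) | CC(C)(C)C(=O)OC(Cl)c1cc(OC)c(OC)c(OC)c1 | intermediate (not isolated)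
10 | [2-acetyl-3-(tert-butyldimethylsilyloxy)-5-methoxy-4-(3-methylbut-2-enyl)phenoxy](3,4,5-trimethoxyphenyl)methyl pivalate (racemic) | CC(=O)c1c(OC(OC(=O)C(C)(C)C)c2cc(OC)c(OC)c(OC)c2)cc(OC)c(CC=C(C)C)c1O[Si](C)(C)C(C)(C)C | intermediate
11 | [3-(tert-butyldimethylsilyloxy)-5-methoxy-4-(3-methylbut-2-enyl)-2-[1-(triethylsilyloxy)ethenyl]phenoxy](3,4,5-trimethoxyphenyl)methyl pivalate (racemic at the hemiacetal ester carbon) | COc1cc(OC(OC(=O)C(C)(C)C)c2cc(OC)c(OC)c(OC)c2)c(C(=C)O[Si](CC)(CC)CC)c(O[Si](C)(C)C(C)(C)C)c1CC=C(C)C | intermediate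
12 | (2S)-5-(tert-butyldimethylsilyloxy)-7-methoxy-6-(3-methylbut-2-enyl)-2-(3,4,5-trimethoxyphenyl)chroman-4-one | COc1cc2c(c(O[Si](C)(C)C(C)(C)C)c1CC=C(C)C)C(=O)C[C@@H](c1cc(OC)c(OC)c(OC)c1)O2 | intermediate
13 | artoflavanone, (2S)-5-hydroxy-7-methoxy-6-(3-methylbut-2-enyl)-2-(3,4,5-trimethoxyphenyl)chroman-4-one | COc1cc2c(c(O)c1CC=C(C)C)C(=O)C[C@@H](c1cc(OC)c(OC)c(OC)c1)O2 | target

**Step count and risks**

Total step count: 7. Longest linear sequence: 7 steps (1 to 13); aldehyde 8 enters at step 4.

Steps most likely to fail:

1. Step 6 (new method). The counter-anion may discriminate the cation faces poorly, a racemic background closure may compete, the cation may be captured intermolecularly or hydrolysed instead of closing the ring, or the acid may simply strip the enol silane. Fallback with known chemistry, setting out from 7 and coming back at 12: condensation of 7 with N,N-dimethylformamide dimethyl acetal (toluene, 90 °C) should give the enaminone (E)-1-[2-(tert-butyldimethylsilyloxy)-6-hydroxy-4-methoxy-3-(3-methylbut-2-enyl)phenyl]-3-(dimethylamino)prop-2-en-1-one F1. Mild acid (pyridinium p-toluenesulfonate, toluene, 60 °C) should close it with loss of dimethylamine to 5-(tert-butyldimethylsilyloxy)-7-methoxy-6-(3-methylbut-2-enyl)chromen-4-one F2. Catalytic enantioselective conjugate addition of 3,4,5-trimethoxyphenylboronic acid (COc1cc(B(O)O)cc(OC)c1OC) to F2 then gives 12 (Pd(OCOCF3)2, the enantiomer of 4-tert-butyl-2-(pyridin-2-yl)-4,5-dihydrooxazole that delivers the (S)-flavanone, NH4PF6, water, 1,2-dichloroethane, 60 °C, no base). Here C2 is set by the chiral ligand on palladium.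

2. Step 4. The phenoxide may be acylated instead of alkylated, the electron-rich ring may be C-alkylated, or the hemiacetal ester may solvolyse during isolation. Fallback, setting out from 7 and 8 and coming back at 12: 8, 1H-benzotriazole and SOCl2 should give crystalline 1-[chloro(3,4,5-trimethoxyphenyl)methyl]-1H-benzotriazole F3. The sodium salt of 7 displaces its chloride to give the base-stable N,O-acetal 1-[2-[(benzotriazol-1-yl)(3,4,5-trimethoxyphenyl)methoxy]-6-(tert-butyldimethylsilyloxy)-4-methoxy-5-(3-methylbut-2-enyl)phenyl]ethanone F4. KN(SiMe3)2 and Et3SiCl convert it into the triethylsilyl enol ether F5. F5 is closed with the catalyst of step 6 (enantiomer selected for the 2S configuration) to 12, benzotriazole leaving as its N-silyl derivative. Formation of α-(aryloxy)alkylbenzotriazoles from phenoxides and their acid-induced ionisation to oxocarbenium ions are established; the cyclisation of F5 under the chiral acid is not. This variant also removes the ester from the enolisation step.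

3. Step 3. The rearrangement may stop at the ortho (1,1-dimethylallyl) stage, give cyclised by-products, or scramble the silyl group at 195 °C. Fallback, setting out from 1 and 2 and coming back at 10: direct C-prenylation of the symmetrical 1 (aqueous KOH, 0 °C, only one mono-C-prenyl isomer possible) should give 1-[2,6-dihydroxy-4-methoxy-3-(3-methylbut-2-enyl)phenyl]ethanone F6. O-alkylation of its less hindered hydroxyl, the one remote from prenyl, with chloro ester 9 (NaH, THF, 0 °C) gives [2-acetyl-3-hydroxy-5-methoxy-4-(3-methylbut-2-enyl)phenoxy](3,4,5-trimethoxyphenyl)methyl pivalate F7, and silylation (TBSCl, imidazole) gives 10. Regiocontrol then rests on sterics alone and is to be confirmed by NOE.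

**Further compounds**

F1 | step 6 | (E)-1-[2-(tert-butyldimethylsilyloxy)-6-hydroxy-4-methoxy-3-(3-methylbut-2-enyl)phenyl]-3-(dimethylamino)prop-2-en-1-one | CN(C)/C=C/C(=O)c1c(O)cc(OC)c(CC=C(C)C)c1O[Si](C)(C)C(C)(C)C
F2 | step 6 | 5-(tert-butyldimethylsilyloxy)-7-methoxy-6-(3-methylbut-2-enyl)chromen-4-one | COc1cc2occc(=O)c2c(O[Si](C)(C)C(C)(C)C)c1CC=C(C)C
F3 | step 4 | 1-[chloro(3,4,5-trimethoxyphenyl)methyl]-1H-benzotriazole (racemic) | COc1cc(C(Cl)n2nnc3ccccc32)cc(OC)c1OC
F4 | step 4 | 1-[2-[(benzotriazol-1-yl)(3,4,5-trimethoxyphenyl)methoxy]-6-(tert-butyldimethylsilyloxy)-4-methoxy-5-(3-methylbut-2-enyl)phenyl]ethanone (racemic) | CC(=O)c1c(OC(n2nnc3ccccc32)c2cc(OC)c(OC)c(OC)c2)cc(OC)c(CC=C(C)C)c1O[Si](C)(C)C(C)(C)C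
F5 | step 4 | triethylsilyl enol ether of F4 (racemic) | COc1cc(OC(n2nnc3ccccc32)c2cc(OC)c(OC)c(OC)c2)c(C(=C)O[Si](CC)(CC)CC)c(O[Si](C)(C)C(C)(C)C)c1CC=C(C)C
F6 | step 3 | 1-[2,6-dihydroxy-4-methoxy-3-(3-methylbut-2-enyl)phenyl]ethanone | CC(=O)c1c(O)cc(OC)c(CC=C(C)C)c1O
F7 | step 3 | [2-acetyl-3-hydroxy-5-methoxy-4-(3-methylbut-2-enyl)phenoxy](3,4,5-trimethoxyphenyl)methyl pivalate (racemic) | CC(=O)c1c(OC(OC(=O)C(C)(C)C)c2cc(OC)c(OC)c(OC)c2)cc(OC)c(CC=C(C)C)c1O
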